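**Retrosynthetic overview**
1. Positions follow 2,3-dihydro-1-benzofuran numbering; ring A is the carbocycle C3a–C4–C5–C6–C7–C7a and ring B is O1–C2–C3–C3a–C7a. Both rings are closed in the last step from an open chain C2–C3–C3a=C4–C5–C6–C7–C7a: first C3a–C7a (ring A), then O1–C2 (ring B).
2. Enabling feature: the vinylogous ester O1–C7a=C7–C6=O of ring A is the enol ether of a cyclohexane-1,3-dione. Read backwards, C7a is the ester carbon of a β-keto ester (acyl electrophile for an alkenyl anion at C3a), and O1 is its enol oxygen, held next to C3a and placed for five-membered closure onto the readily ionised veratryl carbon C2.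
3. The open-chain precursor 17 carries a (Z)-alkenyl iodide at C3a and a silyl-masked β-keto ester (C6, C7, C7a) on the quaternary C5. The C6–C7 bond comes from a Claisen condensation, C5 from an enantioselective allylboration of an α-keto ester, and the C3a–I bond from hydroiodination of an ynone.
4. The α-keto ester comes from the alkyne C3a≡C4 and diethyl oxalate; the alkyne with C3 (and a provisional C2 carbinol) comes from (S)-but-3-yn-2-ol and 3,4-dimethoxybenzaldehyde by SE2′ propargylation.
5. Stereocontrol: C3 by chirality transfer (step 2), C5 by catalyst (step 6), C2 by C3 during closure of ring B (step 10).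

Key step: step 10

Remark on the chemistry: the C2 configuration from step 2 is provisional, because C2 is ionised and reset in step 10, so only the major anti series is drawn; enol ether 17 is drawn as its (2Z) isomer and would be used as whatever mixture of enol-ether isomers forms.

**Step 1**
Reactants: 1 (S)-but-3-yn-2-ol
Product: 2 (S)-but-3-yn-2-yl methanesulfonate
Conditions: MsCl, Et3N, CH2Cl2, −78 to 0 °C
Reagents that add atoms: methanesulfonyl chloride, CS(=O)(=O)Cl
Why: Sulfonylation at oxygen (mesylate formation) should activate the propargylic position without touching the stereocentre.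

**Step 2**
Reactants: 2 (S)-but-3-yn-2-yl methanesulfonate; 3 3,4-dimethoxybenzaldehyde
Product: 5 (1R,2R)-1-(3,4-dimethoxyphenyl)-2-methylbut-3-yn-1-ol, via allenylzinc reagent 4 (not isolated)
Conditions: Pd(OAc)2 (5 mol%), PPh3 (5 mol%), Et2Zn (3 equiv), THF, −78 to −20 °C; aq. NH4Cl
Reagents that add atoms: none
Why: Zerovalent palladium (from Pd(OAc)2 and Et2Zn) should open the mesylate anti (SN2′), and the allenylzinc 4 formed by transmetalation should add to the aldehyde through a cyclic SE2′ transition state (palladium-catalysed allenylzinc propargylation), which transfers the mesylate chirality to C3 with net inversion and favours the anti carbinol at C2.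

**Step 3**
Reactants: 5 (1R,2R)-1-(3,4-dimethoxyphenyl)-2-methylbut-3-yn-1-ol
Product: 6 tert-butyl{[(1R,2R)-1-(3,4-dimethoxyphenyl)-2-methylbut-3-yn-1-yl]oxy}dimethylsilane
Conditions: TBSCl, imidazole, DMF, rt
Reagents that add atoms: tert-butyldimethylsilyl chloride, CC(C)(C)[Si](C)(C)Cl
Why: Silyl ether formation protects the benzylic alcohol for the organolithium and enolate steps and leaves it ionisable by acid in step 10.

**Step 4**
Reactants: 6 silyl ether of the alkynol; 7 diethyl oxalate
Product: 9 ethyl (5R,6R)-6-[(tert-butyldimethylsilyl)oxy]-6-(3,4-dimethoxyphenyl)-5-methyl-2-oxohex-3-ynoate, via lithium acetylide 8 (not isolated)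
Conditions: n-BuLi, THF, −78 °C; then added to 7 (3 equiv), THF, −78 °C; then AcOH
Reagents that add atoms: none
Why: Nucleophilic acyl substitution of the lithium acetylide on excess diethyl oxalate at −78 °C, where the tetrahedral adduct survives until the quench, should stop at the alkynyl α-keto ester.

**Step 5**
Reactants: 9 alkynyl α-keto ester
Product: 10 ethyl (3Z,5S,6R)-6-[(tert-butyldimethylsilyl)oxy]-6-(3,4-dimethoxyphenyl)-4-iodo-5-methyl-2-oxohex-3-enoate
Conditions: NaI (1.5 equiv), AcOH (2 equiv), MeCN, 0 °C to rt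
Reagents that add atoms: sodium iodide, [Na+].[I-]
Why: Conjugate hydroiodination of the ynone (iodide adds to the β-carbon, protonation anti) should give the (Z)-β-iodo enone under kinetic control, which places iodine at the future C3a cis to the future C5.

**Step 6**
Reactants: 10 (Z)-iodo α-keto ester; 11 2-allyl-4,4,5,5-tetramethyl-1,3,2-dioxaborolane
Product: 12 ethyl (2S,3Z,5S,6R)-2-allyl-6-[(tert-butyldimethylsilyl)oxy]-6-(3,4-dimethoxyphenyl)-2-hydroxy-4-iodo-5-methylhex-3-enoate
Conditions: valine-derived aminophenol organocatalyst (2.5 mol%, the antipode that gives Re-face addition), NaOt-Bu (5 mol%), MeOH (1.5 equiv), toluene, 22 °C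
Reagents that add atoms: none
Why: Catalytic enantioselective allylboration of an α-keto ester (closed six-membered boron transition state, strictly 1,2) should set the tertiary carbinol, and allyl delivery to the Re face of the ketone gives the (S) centre that becomes C5.

**Step 7**
Reactants: 12 tertiary alcohol
Product: 13 ethyl (2S,3Z,5S,6R)-2-allyl-6-[(tert-butyldimethylsilyl)oxy]-6-(3,4-dimethoxyphenyl)-4-iodo-2-methoxy-5-methylhex-3-enoate
Conditions: MeOTf, 2,6-di-tert-butyl-4-methylpyridine, CH2Cl2, rt
Reagents that add atoms: methyl trifluoromethanesulfonate, COS(=O)(=O)C(F)(F)F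
Why: O-Alkylation with methyl triflate and a hindered pyridine (ether formation without a free alkoxide) should methylate the tertiary alcohol and avoids the anionic oxy-Cope rearrangement open to a 3-oxido-1,5-diene.

**Step 8**
Reactants: 13 α-methoxy ester; 14 ethyl acetate
Product: 16 ethyl (4S,5Z,7S,8R)-4-allyl-8-[(tert-butyldimethylsilyl)oxy]-8-(3,4-dimethoxyphenyl)-6-iodo-4-methoxy-7-methyl-3-oxooct-5-enoate, via lithium enolate of ethyl acetate 15 (not isolated)
Conditions: LiN(i-Pr)2 (3 equiv), 14 (3 equiv), THF, −78 °C; then 13, −78 to −20 °C; aq. NH4Cl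
Reagents that add atoms: none
Why: Crossed Claisen condensation of the non-enolisable, α-alkoxy-activated ester with enolate 15 should give the β-keto ester, driven by deprotonation of the product.

**Step 9**
Reactants: 16 β-keto ester
Product: 17 ethyl (2Z,4S,5Z,7S,8R)-4-allyl-3,8-bis[(tert-butyldimethylsilyl)oxy]-8-(3,4-dimethoxyphenyl)-6-iodo-4-methoxy-7-methylocta-2,5-dienoate
Conditions: TBSOTf, Et3N, CH2Cl2, −78 to 0 °C
Reagents that add atoms: tert-butyldimethylsilyl trifluoromethanesulfonate, CC(C)(C)[Si](C)(C)OS(=O)(=O)C(F)(F)F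
Why: Soft enolisation and O-silylation of the β-keto ester (silyl enol ether formation) removes the acidic C7–H and masks the C6 ketone for the halogen–lithium exchange.

**Step 10**
Reactants: 17 silyl-masked iodo β-keto ester
Product: 21 (2R,3R,5S)-5-allyl-2-(3,4-dimethoxyphenyl)-5-methoxy-3-methyl-2,3-dihydro-1-benzofuran-6(5H)-one, via alkenyllithium 18 (not isolated), via lithium dionate 19 (not isolated), via hydroxydienone 20 (not isolated)
Conditions: t-BuLi (2.1 equiv), THF, −78 to 0 °C; then CF3CO2H (5 equiv), CH2Cl2, 0 °C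
Reagents that add atoms: none
Why: Proposed new method: iodine–lithium exchange at C3a, faster than any attack on the ester, should give alkenyllithium 18, whose carbanion adds to the ester carbonyl C7a and expels ethoxide (C3a–C7a; ring A by 6-exo-trig acyl substitution), and the ethoxide then strips the enol silyl group to leave the cross-conjugated dionate 19. CF3CO2H protonates 19 to 20 and ionises the veratryl silyl ether at C2, and the enol oxygen O1, the only nucleophile that can reach this centre, captures it (O1–C2; ring B, a five-membered closure on a benzylic cation, formally 5-exo-tet). The closest known reaction types are the Parham cyclisation of exchange-generated organolithiums onto esters and the acid-mediated closure of 2-(1-aryl-1-hydroxypropan-2-yl)phenols to trans-2-aryl-3-methyl-2,3-dihydrobenzofurans; new is their telescoping on a silyl-masked β-keto ester. C2, the only new stereocentre, is set by C3: the closure is reversible under the acid and places the aryl group trans to the C3 methyl, so the C2 configuration carried from step 2 does not matter. The step needs chemoselective exchange and attack at C7a only: the (Z)-iodide holds C3a on the same side as C5, attack at C6 would need a four-membered ring, and the enol-ether geometry need not be controlled because a 1,5 O-to-O silyl shift to the acyl ketene acetal lets the C6–C7 bond rotate before addition. Silyl protection of the enol removes the acidic C7–H that would otherwise quench 18, and the quaternary C5 cannot epimerise.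

**Compound list**
1 | (S)-but-3-yn-2-ol | C#C[C@H](C)O | starting material
2 | (S)-but-3-yn-2-yl methanesulfonate | C#C[C@H](C)OS(C)(=O)=O | intermediate
3 | 3,4-dimethoxybenzaldehyde | COc1ccc(C=O)cc1OC | starting material
4 | (aR)-buta-1,2-dien-1-yl(ethyl)zinc | CC([H])=[C@]=C([H])[Zn]CC | intermediate (not isolated)
5 | (1R,2R)-1-(3,4-dimethoxyphenyl)-2-methylbut-3-yn-1-ol | C#C[C@@H](C)[C@@H](O)c1ccc(OC)c(OC)c1 | intermediate
6 | tert-butyl{[(1R,2R)-1-(3,4-dimethoxyphenyl)-2-methylbut-3-yn-1-yl]oxy}dimethylsilane | C#C[C@@H](C)[C@@H](O[Si](C)(C)C(C)(C)C)c1ccc(OC)c(OC)c1 | intermediate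
7 | diethyl oxalate | CCOC(=O)C(=O)OCC | starting material
8 | {(3R,4R)-4-[(tert-butyldimethylsilyl)oxy]-4-(3,4-dimethoxyphenyl)-3-methylbut-1-yn-1-yl}lithium | [Li]C#C[C@@H](C)[C@@H](O[Si](C)(C)C(C)(C)C)c1ccc(OC)c(OC)c1 | intermediate (not isolated)
9 | ethyl (5R,6R)-6-[(tert-butyldimethylsilyl)oxy]-6-(3,4-dimethoxyphenyl)-5-methyl-2-oxohex-3-ynoate | CCOC(=O)C(=O)C#C[C@@H](C)[C@@H](O[Si](C)(C)C(C)(C)C)c1ccc(OC)c(OC)c1 | intermediate
10 | ethyl (3Z,5S,6R)-6-[(tert-butyldimethylsilyl)oxy]-6-(3,4-dimethoxyphenyl)-4-iodo-5-methyl-2-oxohex-3-enoate | CCOC(=O)C(=O)/C=C(\I)[C@@H](C)[C@@H](O[Si](C)(C)C(C)(C)C)c1ccc(OC)c(OC)c1 | intermediate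
11 | 2-allyl-4,4,5,5-tetramethyl-1,3,2-dioxaborolane | C=CCB1OC(C)(C)C(C)(C)O1 | starting material
12 | ethyl (2S,3Z,5S,6R)-2-allyl-6-[(tert-butyldimethylsilyl)oxy]-6-(3,4-dimethoxyphenyl)-2-hydroxy-4-iodo-5-methylhex-3-enoate | C=CC[C@](O)(/C=C(\I)[C@@H](C)[C@@H](O[Si](C)(C)C(C)(C)C)c1ccc(OC)c(OC)c1)C(=O)OCC | intermediate
13 | ethyl (2S,3Z,5S,6R)-2-allyl-6-[(tert-butyldimethylsilyl)oxy]-6-(3,4-dimethoxyphenyl)-4-iodo-2-methoxy-5-methylhex-3-enoate | C=CC[C@](OC)(/C=C(\I)[C@@H](C)[C@@H](O[Si](C)(C)C(C)(C)C)c1ccc(OC)c(OC)c1)C(=O)OCC | intermediate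
14 | ethyl acetate | CCOC(C)=O | starting material
15 | lithium 1-ethoxyethen-1-olate (lithium enolate of ethyl acetate) | C=C(OCC)[O-].[Li+] | intermediate (not isolated)
16 | ethyl (4S,5Z,7S,8R)-4-allyl-8-[(tert-butyldimethylsilyl)oxy]-8-(3,4-dimethoxyphenyl)-6-iodo-4-methoxy-7-methyl-3-oxooct-5-enoate | C=CC[C@](OC)(/C=C(\I)[C@@H](C)[C@@H](O[Si](C)(C)C(C)(C)C)c1ccc(OC)c(OC)c1)C(=O)CC(=O)OCC | intermediate
17 | ethyl (2Z,4S,5Z,7S,8R)-4-allyl-3,8-bis[(tert-butyldimethylsilyl)oxy]-8-(3,4-dimethoxyphenyl)-6-iodo-4-methoxy-7-methylocta-2,5-dienoate | C=CC[C@](OC)(/C=C(\I)[C@@H](C)[C@@H](O[Si](C)(C)C(C)(C)C)c1ccc(OC)c(OC)c1)/C(O[Si](C)(C)C(C)(C)C)=C/C(=O)OCC | intermediate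
18 | ethyl (2Z,4S,5E,7R,8R)-4-allyl-3,8-bis[(tert-butyldimethylsilyl)oxy]-8-(3,4-dimethoxyphenyl)-6-lithio-4-methoxy-7-methylocta-2,5-dienoate | C=CC[C@](OC)(/C=C(\[Li])[C@@H](C)[C@@H](O[Si](C)(C)C(C)(C)C)c1ccc(OC)c(OC)c1)/C(O[Si](C)(C)C(C)(C)C)=C/C(=O)OCC | intermediate (not isolated)
19 | lithium (6S)-6-allyl-4-{(1R,2R)-1-[(tert-butyldimethylsilyl)oxy]-1-(3,4-dimethoxyphenyl)propan-2-yl}-6-methoxy-3-oxocyclohexa-1,4-dien-1-olate | C=CC[C@]1(OC)C=C([C@@H](C)[C@@H](O[Si](C)(C)C(C)(C)C)c2ccc(OC)c(OC)c2)C(=O)C=C1[O-].[Li+] | intermediate (not isolated)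
20 | (6S)-6-allyl-4-{(1R,2R)-1-[(tert-butyldimethylsilyl)oxy]-1-(3,4-dimethoxyphenyl)propan-2-yl}-3-hydroxy-6-methoxycyclohexa-2,4-dien-1-one | C=CC[C@]1(OC)C=C([C@@H](C)[C@@H](O[Si](C)(C)C(C)(C)C)c2ccc(OC)c(OC)c2)C(O)=CC1=O | intermediate (not isolated)
21 | (2R,3R,5S)-5-allyl-2-(3,4-dimethoxyphenyl)-5-methoxy-3-methyl-2,3-dihydro-1-benzofuran-6(5H)-one | C=CC[C@]1(OC)C=C2C(=CC1=O)O[C@@H](c1ccc(OC)c(OC)c1)[C@@H]2C | target

**Step count and risks**
Total step count: 10. Longest linear sequence: 10 steps (1 to 21).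

Steps most likely to fail:

Step 10 (Proposed new method). The alkenyllithium may be consumed before it reaches C7a: by O-to-C silyl migration, by loss of methoxide from C5 to give an allene, or because the enol ether stays in a rotamer that cannot close. In the acid stage the C2 cation may lose a proton towards C3 instead of being captured, which would erode the C3 centre. The fallback uses known reactions only and sets out from 16. LiBH4 in THF should reduce keto ester 16 to the iodo diol F1. TEMPO with PhI(OAc)2 should oxidise only the primary alcohol, giving the β-hydroxy aldehyde F2. An intramolecular Nozaki–Hiyama–Kishi reaction (CrCl2, catalytic NiCl2, DMSO) should close ring A as the cyclohexenediol F3. Dess–Martin periodinane should oxidise both carbinols to the enolised 1,3-dione, which is 20, where the route is rejoined. CF3CO2H then closes ring B to 21 as in the second stage of step 10.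

Step 6. Facial discrimination between the ester and the iodoalkenyl group may be poor, and methoxide may attack the β-iodo enone by addition–elimination. The fallback sets out from 10 and gives up catalyst control: uncatalysed addition of 11 (MeOH, rt) should give 12 together with its C2 epimer F4. The two are diastereomers, because C5 and C6 of the chain are already fixed, and would be separated by chromatography; the route is rejoined at 12.

Step 8. Addition of the ester enolate to the hindered α,α-disubstituted ester may be too slow, so that the enolate self-condenses or reverts on warming. The fallback sets out from 13 and builds the β-keto ester by C–H insertion instead of acyl substitution. i-Bu2AlH at −78 °C should stop at the α-methoxy aldehyde F5, and a Roskamp homologation (ethyl diazoacetate, SnCl2, CH2Cl2) should return to 16.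

**Further compounds**
F1 | step 10 | (3RS,4S,5Z,7S,8R)-4-allyl-8-[(tert-butyldimethylsilyl)oxy]-8-(3,4-dimethoxyphenyl)-6-iodo-4-methoxy-7-methyloct-5-ene-1,3-diol | C=CC[C@](OC)(/C=C(\I)[C@@H](C)[C@@H](O[Si](C)(C)C(C)(C)C)c1ccc(OC)c(OC)c1)C(O)CCO
F2 | step 10 | (3RS,4S,5Z,7S,8R)-4-allyl-8-[(tert-butyldimethylsilyl)oxy]-8-(3,4-dimethoxyphenyl)-3-hydroxy-6-iodo-4-methoxy-7-methyloct-5-enal | C=CC[C@](OC)(/C=C(\I)[C@@H](C)[C@@H](O[Si](C)(C)C(C)(C)C)c1ccc(OC)c(OC)c1)C(O)CC=O
F3 | step 10 | (1RS,3RS,4S)-4-allyl-6-{(1R,2R)-1-[(tert-butyldimethylsilyl)oxy]-1-(3,4-dimethoxyphenyl)propan-2-yl}-4-methoxycyclohex-5-ene-1,3-diol | C=CC[C@]1(OC)C=C([C@@H](C)[C@@H](O[Si](C)(C)C(C)(C)C)c2ccc(OC)c(OC)c2)C(O)CC1O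
F4 | step 6 | ethyl (2R,3Z,5S,6R)-2-allyl-6-[(tert-butyldimethylsilyl)oxy]-6-(3,4-dimethoxyphenyl)-2-hydroxy-4-iodo-5-methylhex-3-enoate | C=CC[C@@](O)(/C=C(\I)[C@@H](C)[C@@H](O[Si](C)(C)C(C)(C)C)c1ccc(OC)c(OC)c1)C(=O)OCC
F5 | step 8 | (2S,3Z,5S,6R)-2-allyl-6-[(tert-butyldimethylsilyl)oxy]-6-(3,4-dimethoxyphenyl)-4-iodo-2-methoxy-5-methylhex-3-enal | C=CC[C@](OC)(/C=C(\I)[C@@H](C)[C@@H](O[Si](C)(C)C(C)(C)C)c1ccc(OC)c(OC)c1)C=O
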